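Partner enters at a steady rate, so the amount fed grows in step with the clock. If the rate is first order in the partner present, and if the catalyst loading is held, the substrates stay at their charge and the partner fed stays in the flask, product grows with the feed and with the square of time.

| setting | Saturday's | Friday's | Thursday's | flask |
|---|---|---|---|---|
| left-handed substrate | 0.20 M | 0.20 M | 0.20 M | 0.20 M |
| right-handed substrate | 0.20 M | 0.20 M | 0.20 M | 0.20 M |
| partner | 0.55 equiv (fed, over 30 min) | 2.2 equiv (fed, over 30 min) | 1.1 equiv (fed, over 30 min) | 1.10 equiv (fed, over 30 min) |
| catalyst | 0.46 mol% | 0.46 mol% | 0.23 mol% | 0.46 mol% |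
| remark | run made earlier | run made earlier | run made earlier |  |
| time |  |  |  | 30 min |

| run | time / min | left-handed product / % | left-handed substrate / % |
|---|---|---|---|
| Saturday's | 1.50 | 1.0 | 49.9 |
| Saturday's | 5.00 | 0 | 49.9 |
| Saturday's | 8.00 | 0.4 | 49.4 |
| Saturday's | 12.0 | 0.7 | 49.2 |
| Saturday's | 20.0 | 1.1 | 48.5 |
| Friday's | 1.33 | 0 | 49.9 |
| Friday's | 2.50 | 0.4 | 49.7 |
| Friday's | 5.00 | 0 | 49.6 |
| Friday's | 10.0 | 2.8 | 48.4 |
| Friday's | 20.0 | 6.3 | 43.9 |
| Thursday's | 1.50 | 0 | 50.1 |
| Thursday's | 5.00 | 0 | 50.3 |
| Thursday's | 8.00 | 0.3 | 50.2 |
| Thursday's | 12.0 | 0.7 | 49.7 |
| Thursday's | 20.0 | 2.3 | 48.4 |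

(scatter of a reading: 0.5 percentage points)

- catalyst is single-handed; left-handed substrate and right-handed substrate are mirror images of each other, charged as a racemate, each of them at the stated concentration

1. the left-handed product in the flask at 30 min, as a percentage of the left-handed substrate and right-handed substrate together charged
2. the left-handed substrate in the flask at 30 min, as a percentage of the left-handed substrate and right-handed substrate together charged
3. concentration of partner at 30 min, in M

We start from Friday's run, which has the catalyst loading of this flask, 0.46 mol%. Its reading at 20.0 min, 6.3%, stands higher than Saturday's 1.1%, so the scatter of 0.5 percentage points weighs less on it. We work in powers of ten. Going from 2.2 equiv to 1.10 equiv subtracts 0.301 from the logarithm, and going from 20.0 min to 30 min adds 0.352. So the reading of 6.3%, with its scatter, becomes 7.09%, which we call the ramp yield: our estimate of the left-handed product in this flask under those conditions.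

Our reckoning then leaves 42.9% left-handed substrate. Taking equivalents on the left-handed substrate, we count 0.220 M of partner fed, and taking away one partner for each left-handed product leaves 0.192 M in our reckoning. The forecast gives 6.5% left-handed product, 43.5% left-handed substrate and 0.41 M partner; its partner stands above ours, and it says “I assume equiv refers to total substrate”.

The flask gives 6.55% left-handed product, 43.5% left-handed substrate and 0.146 M partner.

    partner + catalyst + left-handed substrate → catalyst + left-handed product (k = 1.40 M⁻² s⁻¹)
    2 partner → homo dimer (k = 0.00100 M⁻¹ s⁻¹)
    partner + catalyst + right-handed substrate → catalyst + right-handed product (k = 0.780 M⁻² s⁻¹)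
    catalyst ⇌ dormant form (K = 0.450, k = 0.00100 s⁻¹)

In this flask, 66% of the partner charge remains, less than the 92% of right-handed substrate. The ramp yield stood 0.54 points above the left-handed product found. For the same flask with 4.40 equiv of partner, the logarithm rises by 0.602, so the ramp yield becomes 28.4%. That flask gave 18.6% left-handed product, with 63% of its left-handed substrate charge remaining.

Readings and results are calculated with constants of no real substance; scatter was added.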